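**Plan**

1. The target is a 3,7,7-trisubstituted 6,7-dihydrooxepin-2(5H)-one (ring atoms O1, C2 carbonyl, C3=C4, C5, C6, C7; C1′ is the carbinol carbon on C7; the same locants are used for the open-chain precursors).
2. After removal of two silyl ethers, the retrosynthesis cuts O1–C7. The lactone is the product of 7-exo opening of a cis-2,2,3-trisubstituted oxirane (C7/C1′) by the carboxyl group of a (Z)-2-alkylidene acid. This is possible because the methyl-bearing tertiary oxirane carbon C7 lies five atoms from the carboxyl oxygen, and the cis C3=C4 bond holds C2 and C5 on the same side.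
3. Further cuts, in order: C3=C4 (Still–Gennari olefination of an epoxy aldehyde with an α-alkylated phosphonoacetate), C5–C6 (cyanomethyl displacement of an epoxy triflate), the oxirane (Sharpless epoxidation), and C7=C1′ (Still–Gennari olefination of a nerol-derived aldehyde).
4. Forward order: nerol → C6 aldehyde → (Z)-enoate → (Z)-allylic alcohol → cis-epoxy alcohol → epoxy aldehyde → union with the phosphonate → epoxy acid → oxepinone (the only ring) → desilylation.
5. Both stereocentres come from one Sharpless epoxidation (diethyl L-(+)-tartrate) of a (Z)-allylic alcohol, giving the (2S,3R)-cis-oxirane. Ring closure inverts C7 (S to R) and leaves C1′ (R) untouched.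
6. The three Z olefins come from nerol, from two Still–Gennari olefinations, and from a Z-selective Wittig reaction of an α-silyloxy ketone.

Key step: step 14

**Route**

Step 1
Reactants: 1 nerol
Product: 2 tert-butyl{[(2Z)-3,7-dimethylocta-2,6-dien-1-yl]oxy}diphenylsilane
Conditions: t-BuPh2SiCl, imidazole, DMF, 0 °C → rt
Reagents that add atoms: tert-butyl(chloro)diphenylsilane, CC(C)(C)[Si](Cl)(c1ccccc1)c1ccccc1
Why: Standard imidazole-mediated silylation of a primary allylic alcohol; the bulky, acid-tolerant silyl ether also shields and inductively deactivates the adjacent olefin for step 2.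

Step 2
Reactants: 2 tert-butyl{[(2Z)-3,7-dimethylocta-2,6-dien-1-yl]oxy}diphenylsilane
Product: 3 tert-butyl{[(2Z)-5-(3,3-dimethyloxiran-2-yl)-3-methylpent-2-en-1-yl]oxy}diphenylsilane (racemic at the oxirane carbon)
Conditions: 3-chloroperoxybenzoic acid (1.0 equiv), CH2Cl2, −20 °C
Reagents that add atoms: 3-chloroperoxybenzoic acid, OOC(=O)c1cccc(Cl)c1
Why: Prilezhaev epoxidation should prefer the more electron-rich, unhindered terminal trisubstituted olefin over the one deactivated by the allylic silyloxy group; the new stereocentre is destroyed in step 3.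

Step 3
Reactants: 3 tert-butyl{[(2Z)-5-(3,3-dimethyloxiran-2-yl)-3-methylpent-2-en-1-yl]oxy}diphenylsilane
Product: 4 (4Z)-6-[(tert-butyldiphenylsilyl)oxy]-4-methylhex-4-enal
Conditions: H5IO6 (1.1 equiv), THF/H2O, 0 °C
Reagents that add atoms: none
Why: Periodic acid hydrolyses the epoxide and cleaves the resulting glycol in one operation (Malaprade cleavage), releasing acetone and the aldehyde without touching the Z olefin.

Step 4
Reactants: 4 (4Z)-6-[(tert-butyldiphenylsilyl)oxy]-4-methylhex-4-enal; 5 ethyl 2-[bis(2,2,2-trifluoroethoxy)phosphoryl]propanoate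
Product: 6 ethyl (2Z,6Z)-8-[(tert-butyldiphenylsilyl)oxy]-2,6-dimethylocta-2,6-dienoate
Conditions: 5, KN(SiMe3)2, 18-crown-6, THF, −78 °C; then 4
Reagents that add atoms: none
Why: Still–Gennari olefination, in which the electron-poor trifluoroethyl phosphonate collapses faster than it equilibrates, so the kinetic (Z)-2-methyl enoate with the ester cis to the chain should dominate.

Step 5
Reactants: 6 ethyl (2Z,6Z)-8-[(tert-butyldiphenylsilyl)oxy]-2,6-dimethylocta-2,6-dienoate
Product: 7 (2Z,6Z)-8-[(tert-butyldiphenylsilyl)oxy]-2,6-dimethylocta-2,6-dien-1-ol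
Conditions: i-Bu2AlH (2.2 equiv), CH2Cl2, −78 °C; aq. potassium sodium tartrate
Reagents that add atoms: none
Why: Low-temperature 1,2-reduction of the enoate by i-Bu2AlH gives the allylic alcohol without isomerising either Z olefin or cleaving the silyl ether.

Step 6
Reactants: 7 (2Z,6Z)-8-[(tert-butyldiphenylsilyl)oxy]-2,6-dimethylocta-2,6-dien-1-ol
Product: 8 [(2S,3R)-3-{(3Z)-5-[(tert-butyldiphenylsilyl)oxy]-3-methylpent-3-en-1-yl}-2-methyloxiran-2-yl]methanol
Conditions: Ti(OiPr)4 (0.2 equiv), diethyl L-(+)-tartrate (0.24 equiv), t-BuOOH, 4 Å MS, CH2Cl2, −20 °C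
Reagents that add atoms: tert-butyl hydroperoxide, CC(C)(C)OO
Why: Katsuki–Sharpless asymmetric epoxidation, in which only the free allylic alcohol binds titanium and the L-(+)-tartrate ligand directs oxygen to the face giving the (2S,3R)-oxirane; the cis relationship is inherited from the Z olefin.

Step 7
Reactants: 8 [(2S,3R)-3-{(3Z)-5-[(tert-butyldiphenylsilyl)oxy]-3-methylpent-3-en-1-yl}-2-methyloxiran-2-yl]methanol; 9 acetonitrile
Product: 11 3-[(2S,3R)-3-{(3Z)-5-[(tert-butyldiphenylsilyl)oxy]-3-methylpent-3-en-1-yl}-2-methyloxiran-2-yl]propanenitrile, via triflate 10 (not isolated)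
Conditions: Tf2O, 2,6-lutidine, CH2Cl2, −78 °C; then LiCH2CN (from 9 and n-BuLi, 4 equiv), THF, −78 → −40 °C
Reagents that add atoms: trifluoromethanesulfonic anhydride, O=S(=O)(OS(=O)(=O)C(F)(F)F)C(F)(F)F (supplies the triflyl group of 10 only)
Why: The primary triflate is displaced in an SN2 reaction by lithiated acetonitrile at low temperature, where substitution at the oxiranylmethyl carbon should outrun attack on the trisubstituted oxirane; the stereocentres are not involved.

Step 8
Reactants: 11 3-[(2S,3R)-3-{(3Z)-5-[(tert-butyldiphenylsilyl)oxy]-3-methylpent-3-en-1-yl}-2-methyloxiran-2-yl]propanenitrile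
Product: 13 3-[(2S,3R)-3-{(3Z)-5-[(tert-butyldiphenylsilyl)oxy]-3-methylpent-3-en-1-yl}-2-methyloxiran-2-yl]propanal, via aldimine 12 (not isolated)
Conditions: i-Bu2AlH (1.2 equiv), CH2Cl2, −78 °C; then aq. potassium sodium tartrate, rt
Reagents that add atoms: water, O
Why: Standard i-Bu2AlH reduction of a nitrile, in which one hydride gives an N-aluminio imine that is stable at −78 °C and hydrolyses on work-up to the aldehyde while the oxirane and silyl ether stay inert.

Step 9
Reactants: 14 (3-hydroxypropyl)triphenylphosphonium bromide; 15 1-[(tert-butyldimethylsilyl)oxy]propan-2-one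
Product: 16 (3Z)-5-[(tert-butyldimethylsilyl)oxy]-4-methylpent-3-en-1-ol
Conditions: 14, KN(SiMe3)2 (2.05 equiv), THF, 0 °C; then 15, −78 °C → rt
Reagents that add atoms: none
Why: Wittig reaction of a non-stabilised ylide with an α-silyloxy methyl ketone, a ketone class known to give the trisubstituted olefin with the oxygenated carbon cis to the chain (Z); the second equivalent of base only converts the hydroxyl into its alkoxide.

Step 10
Reactants: 16 (3Z)-5-[(tert-butyldimethylsilyl)oxy]-4-methylpent-3-en-1-ol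
Product: 17 tert-butyl{[(2Z)-5-iodo-2-methylpent-2-en-1-yl]oxy}dimethylsilane
Conditions: I2, PPh3, imidazole, CH2Cl2, 0 °C
Reagents that add atoms: iodine, II
Why: Garegg–Samuelsson (Appel-type) iodination converts the primary alcohol into the iodide under near-neutral conditions that leave the allylic silyl ether and the Z olefin untouched.

Step 11
Reactants: 17 tert-butyl{[(2Z)-5-iodo-2-methylpent-2-en-1-yl]oxy}dimethylsilane; 18 methyl 2-[bis(2,2,2-trifluoroethoxy)phosphoryl]acetate
Product: 19 methyl (5Z)-2-[bis(2,2,2-trifluoroethoxy)phosphoryl]-7-[(tert-butyldimethylsilyl)oxy]-6-methylhept-5-enoate (racemic)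
Conditions: 18 (2 equiv), NaH (1.9 equiv), DMF, 0 °C; then 17, rt
Reagents that add atoms: none
Why: C-alkylation of the sodium phosphonoacetate with the primary iodide (excess 18 to suppress dialkylation) should give the α-substituted Still–Gennari reagent; the new stereocentre is lost in step 12.

Step 12
Reactants: 13 3-[(2S,3R)-3-{(3Z)-5-[(tert-butyldiphenylsilyl)oxy]-3-methylpent-3-en-1-yl}-2-methyloxiran-2-yl]propanal; 19 methyl (5Z)-2-[bis(2,2,2-trifluoroethoxy)phosphoryl]-7-[(tert-butyldimethylsilyl)oxy]-6-methylhept-5-enoate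
Product: 20 methyl (2Z,5Z)-7-[(tert-butyldimethylsilyl)oxy]-2-{3-[(2S,3R)-3-{(3Z)-5-[(tert-butyldiphenylsilyl)oxy]-3-methylpent-3-en-1-yl}-2-methyloxiran-2-yl]propylidene}-6-methylhept-5-enoate
Conditions: 19, KN(SiMe3)2, 18-crown-6, THF, −78 °C; then 13
Reagents that add atoms: none
Why: Still–Gennari olefination with the α-alkylated trifluoroethyl phosphonate should place the ester cis to the aldehyde-derived chain (Z), the geometry needed for ring closure, and the non-nucleophilic phosphonate anion leaves the oxirane intact.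

Step 13
Reactants: 20 methyl (2Z,5Z)-7-[(tert-butyldimethylsilyl)oxy]-2-{3-[(2S,3R)-3-{(3Z)-5-[(tert-butyldiphenylsilyl)oxy]-3-methylpent-3-en-1-yl}-2-methyloxiran-2-yl]propylidene}-6-methylhept-5-enoate
Product: 21 (2Z,5Z)-7-[(tert-butyldimethylsilyl)oxy]-2-{3-[(2S,3R)-3-{(3Z)-5-[(tert-butyldiphenylsilyl)oxy]-3-methylpent-3-en-1-yl}-2-methyloxiran-2-yl]propylidene}-6-methylhept-5-enoic acid
Conditions: LiOH, THF/MeOH/H2O, rt; then cold dilute HCl to pH 5
Reagents that add atoms: lithium hydroxide, [Li+].[OH-]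
Why: Saponification of the methyl ester, to which trisubstituted oxiranes and primary silyl ethers are stable, followed by cold mild acidification liberates the carboxylic acid needed as the internal nucleophile.

Step 14
Reactants: 21 (2Z,5Z)-7-[(tert-butyldimethylsilyl)oxy]-2-{3-[(2S,3R)-3-{(3Z)-5-[(tert-butyldiphenylsilyl)oxy]-3-methylpent-3-en-1-yl}-2-methyloxiran-2-yl]propylidene}-6-methylhept-5-enoic acid
Product: 22 (7R)-3-{(3Z)-5-[(tert-butyldimethylsilyl)oxy]-4-methylpent-3-en-1-yl}-7-{(1R,4Z)-6-[(tert-butyldiphenylsilyl)oxy]-1-hydroxy-4-methylhex-4-en-1-yl}-7-methyl-6,7-dihydrooxepin-2(5H)-one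
Conditions: (1S)-camphor-10-sulfonic acid (0.1 equiv), CH2Cl2 (0.005 M), 0 °C → rt
Reagents that add atoms: none
Why: The sulfonic acid activates the oxirane oxygen, the carbonyl oxygen of the conjugated acid attacks the methyl-bearing oxirane carbon C7 from the face opposite the breaking C–O bond, and proton loss gives the lactone and frees the C1′ hydroxyl. The closest known reaction type is the acid-catalysed intramolecular opening of trisubstituted epoxides by carboxylic acids (epoxy-acid lactonisation), as used for γ- and δ-lactones and in epoxide-opening cascades. The oxepinone ring closes in the 7-exo-tet mode. C7 is set by stereospecific inversion of the (S)-oxirane carbon (giving R), and C1′ keeps the R configuration installed in step 6 because its C–O bond is not broken. The step needs regioselectivity for C7 over C1′, secured because attack at C7 is both the smaller-ring (7 versus 8) and the tertiary, charge-stabilised pathway, and it needs the acid to outcompete olefin participation, secured by the allylic silyloxy groups that deactivate both remote olefins, by the mild acid and by high dilution. Only the Z acid, in which the C3=C4 bond holds C2 and C5 on the same side, can reach C7, so any E isomer from step 12 stays open-chain and is removed here.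

Step 15
Reactants: 22 (7R)-3-{(3Z)-5-[(tert-butyldimethylsilyl)oxy]-4-methylpent-3-en-1-yl}-7-{(1R,4Z)-6-[(tert-butyldiphenylsilyl)oxy]-1-hydroxy-4-methylhex-4-en-1-yl}-7-methyl-6,7-dihydrooxepin-2(5H)-one
Product: 23 (7R)-7-[(1R,4Z)-1,6-dihydroxy-4-methylhex-4-en-1-yl]-3-[(3Z)-5-hydroxy-4-methylpent-3-en-1-yl]-7-methyl-6,7-dihydrooxepin-2(5H)-one
Conditions: Bu4NF (3 equiv), AcOH (3 equiv), THF, 0 °C → rt
Reagents that add atoms: none
Why: Buffered fluoride cleaves both silicon–oxygen bonds, and the acetic acid buffer protects the unsaturated lactone and its tertiary ester linkage from base.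

**Compound list**

1 | nerol, (2Z)-3,7-dimethylocta-2,6-dien-1-ol | CC(C)=CCC/C(C)=C\CO | starting material
2 | tert-butyl{[(2Z)-3,7-dimethylocta-2,6-dien-1-yl]oxy}diphenylsilane | CC(C)=CCC/C(C)=C\CO[Si](c1ccccc1)(c1ccccc1)C(C)(C)C | intermediate
3 | tert-butyl{[(2Z)-5-(3,3-dimethyloxiran-2-yl)-3-methylpent-2-en-1-yl]oxy}diphenylsilane (racemic) | CC1(C)OC1CC/C(C)=C\CO[Si](c1ccccc1)(c1ccccc1)C(C)(C)C | intermediate
4 | (4Z)-6-[(tert-butyldiphenylsilyl)oxy]-4-methylhex-4-enal | O=CCC/C(C)=C\CO[Si](c1ccccc1)(c1ccccc1)C(C)(C)C | intermediate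
5 | ethyl 2-[bis(2,2,2-trifluoroethoxy)phosphoryl]propanoate | CCOC(=O)C(C)P(=O)(OCC(F)(F)F)OCC(F)(F)F | starting material
6 | ethyl (2Z,6Z)-8-[(tert-butyldiphenylsilyl)oxy]-2,6-dimethylocta-2,6-dienoate | CCOC(=O)/C(C)=C\CC/C(C)=C\CO[Si](c1ccccc1)(c1ccccc1)C(C)(C)C | intermediate
7 | (2Z,6Z)-8-[(tert-butyldiphenylsilyl)oxy]-2,6-dimethylocta-2,6-dien-1-ol | OC/C(C)=C\CC/C(C)=C\CO[Si](c1ccccc1)(c1ccccc1)C(C)(C)C | intermediate
8 | [(2S,3R)-3-{(3Z)-5-[(tert-butyldiphenylsilyl)oxy]-3-methylpent-3-en-1-yl}-2-methyloxiran-2-yl]methanol | OC[C@]1(C)O[C@@H]1CC/C(C)=C\CO[Si](c1ccccc1)(c1ccccc1)C(C)(C)C | intermediate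
9 | acetonitrile | CC#N | starting material
10 | [(2S,3R)-3-{(3Z)-5-[(tert-butyldiphenylsilyl)oxy]-3-methylpent-3-en-1-yl}-2-methyloxiran-2-yl]methyl trifluoromethanesulfonate | FC(F)(F)S(=O)(=O)OC[C@]1(C)O[C@@H]1CC/C(C)=C\CO[Si](c1ccccc1)(c1ccccc1)C(C)(C)C | intermediate
11 | 3-[(2S,3R)-3-{(3Z)-5-[(tert-butyldiphenylsilyl)oxy]-3-methylpent-3-en-1-yl}-2-methyloxiran-2-yl]propanenitrile | N#CCC[C@]1(C)O[C@@H]1CC/C(C)=C\CO[Si](c1ccccc1)(c1ccccc1)C(C)(C)C | intermediate
12 | 3-[(2S,3R)-3-{(3Z)-5-[(tert-butyldiphenylsilyl)oxy]-3-methylpent-3-en-1-yl}-2-methyloxiran-2-yl]propan-1-imine | N=CCC[C@]1(C)O[C@@H]1CC/C(C)=C\CO[Si](c1ccccc1)(c1ccccc1)C(C)(C)C | intermediate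
13 | 3-[(2S,3R)-3-{(3Z)-5-[(tert-butyldiphenylsilyl)oxy]-3-methylpent-3-en-1-yl}-2-methyloxiran-2-yl]propanal | O=CCC[C@]1(C)O[C@@H]1CC/C(C)=C\CO[Si](c1ccccc1)(c1ccccc1)C(C)(C)C | intermediate
14 | (3-hydroxypropyl)triphenylphosphonium bromide | OCCC[P+](c1ccccc1)(c1ccccc1)c1ccccc1.[Br-] | starting material
15 | 1-[(tert-butyldimethylsilyl)oxy]propan-2-one | CC(=O)CO[Si](C)(C)C(C)(C)C | starting material
16 | (3Z)-5-[(tert-butyldimethylsilyl)oxy]-4-methylpent-3-en-1-ol | OCC/C=C(/C)CO[Si](C)(C)C(C)(C)C | intermediate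
17 | tert-butyl{[(2Z)-5-iodo-2-methylpent-2-en-1-yl]oxy}dimethylsilane | ICC/C=C(/C)CO[Si](C)(C)C(C)(C)C | intermediate
18 | methyl 2-[bis(2,2,2-trifluoroethoxy)phosphoryl]acetate | COC(=O)CP(=O)(OCC(F)(F)F)OCC(F)(F)F | starting material
19 | methyl (5Z)-2-[bis(2,2,2-trifluoroethoxy)phosphoryl]-7-[(tert-butyldimethylsilyl)oxy]-6-methylhept-5-enoate (racemic) | COC(=O)C(CC/C=C(/C)CO[Si](C)(C)C(C)(C)C)P(=O)(OCC(F)(F)F)OCC(F)(F)F | intermediate
20 | methyl (2Z,5Z)-7-[(tert-butyldimethylsilyl)oxy]-2-{3-[(2S,3R)-3-{(3Z)-5-[(tert-butyldiphenylsilyl)oxy]-3-methylpent-3-en-1-yl}-2-methyloxiran-2-yl]propylidene}-6-methylhept-5-enoate | COC(=O)/C(CC/C=C(/C)CO[Si](C)(C)C(C)(C)C)=C\CC[C@]1(C)O[C@@H]1CC/C(C)=C\CO[Si](c1ccccc1)(c1ccccc1)C(C)(C)C | intermediate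
21 | (2Z,5Z)-7-[(tert-butyldimethylsilyl)oxy]-2-{3-[(2S,3R)-3-{(3Z)-5-[(tert-butyldiphenylsilyl)oxy]-3-methylpent-3-en-1-yl}-2-methyloxiran-2-yl]propylidene}-6-methylhept-5-enoic acid | OC(=O)/C(CC/C=C(/C)CO[Si](C)(C)C(C)(C)C)=C\CC[C@]1(C)O[C@@H]1CC/C(C)=C\CO[Si](c1ccccc1)(c1ccccc1)C(C)(C)C | intermediate
22 | (7R)-3-{(3Z)-5-[(tert-butyldimethylsilyl)oxy]-4-methylpent-3-en-1-yl}-7-{(1R,4Z)-6-[(tert-butyldiphenylsilyl)oxy]-1-hydroxy-4-methylhex-4-en-1-yl}-7-methyl-6,7-dihydrooxepin-2(5H)-one | CC(C)(C)[Si](C)(C)OC/C(C)=C\CCC1=CCC[C@](C)([C@H](O)CC/C(C)=C\CO[Si](c2ccccc2)(c2ccccc2)C(C)(C)C)OC1=O | intermediate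
23 | (7R)-7-[(1R,4Z)-1,6-dihydroxy-4-methylhex-4-en-1-yl]-3-[(3Z)-5-hydroxy-4-methylpent-3-en-1-yl]-7-methyl-6,7-dihydrooxepin-2(5H)-one | C/C(=C/CCC1=CCC[C@](C)([C@H](O)CC/C(C)=C\CO)OC1=O)CO | target

**Step count and risks**

Total step count: 15. Longest linear sequence: 12 (steps 1–8, then 12–15).

Steps most likely to fail:

1. Step 14. Closure of the seven-membered ring may be slower than acid-induced rearrangement of the oxirane, participation of a neighbouring olefin, or loss of a silyl ether. The fallback sets out from 20 and comes back to the route at 23. Dilute HClO4 in THF/H2O at 0 °C should open the oxirane by attack of water at the tertiary carbon with inversion, giving the diol ester F1. Et3SiCl and imidazole should silylate only the secondary hydroxyl, giving the triethylsilyl ether F2. LiOH then gives the hydroxy acid F3. Shiina lactonisation (2-methyl-6-nitrobenzoic anhydride, DMAP, toluene, high dilution) onto the tertiary hydroxyl gives the silylated lactone F4. Bu4NF/AcOH then removes all three silyl groups to give 23. In this variant the ring is closed by acylation instead of by opening of the oxirane.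

2. Step 7. Substitution at the hindered oxiranylmethyl carbon may be slow, letting the carbanion open the oxirane or the triflate decompose. The fallback sets out from 8 and comes back at 11. Dess–Martin periodinane oxidation gives the epoxy aldehyde F5. Horner–Wadsworth–Emmons reaction with diethyl (cyanomethyl)phosphonate (LiCl, DBU, MeCN; Masamune–Roush conditions) gives the unsaturated nitrile F6. Diimide, generated from 2-nitrobenzenesulfonohydrazide and Et3N, should then reduce the disubstituted conjugated double bond in preference to the trisubstituted olefin and leave the oxirane untouched, giving 11.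

3. Step 9. The alkoxide-bearing ylide may erode the Z selectivity of the Wittig reaction. The fallback sets out from 5 (with purchased 3-[(4-methoxybenzyl)oxy]propanal) and comes back at 16. Still–Gennari olefination (KN(SiMe3)2, 18-crown-6, THF, −78 °C) gives the Z enoate F7. Reduction with i-Bu2AlH gives the allylic alcohol F8. Silylation with t-BuMe2SiCl and imidazole gives the silyl ether F9. Oxidative removal of the 4-methoxybenzyl group with DDQ (CH2Cl2/pH 7 buffer) gives 16.

**Further compounds**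

F1 | step 14 | methyl (2Z,5Z)-7-[(tert-butyldimethylsilyl)oxy]-2-[(4R,5R,8Z)-10-[(tert-butyldiphenylsilyl)oxy]-4,5-dihydroxy-4,8-dimethyldec-8-en-1-ylidene]-6-methylhept-5-enoate | COC(=O)/C(CC/C=C(/C)CO[Si](C)(C)C(C)(C)C)=C\CC[C@@](C)(O)[C@H](O)CC/C(C)=C\CO[Si](c1ccccc1)(c1ccccc1)C(C)(C)C
F2 | step 14 | methyl (2Z,5Z)-7-[(tert-butyldimethylsilyl)oxy]-2-[(4R,5R,8Z)-10-[(tert-butyldiphenylsilyl)oxy]-4-hydroxy-4,8-dimethyl-5-[(triethylsilyl)oxy]dec-8-en-1-ylidene]-6-methylhept-5-enoate | COC(=O)/C(CC/C=C(/C)CO[Si](C)(C)C(C)(C)C)=C\CC[C@@](C)(O)[C@H](O[Si](CC)(CC)CC)CC/C(C)=C\CO[Si](c1ccccc1)(c1ccccc1)C(C)(C)C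
F3 | step 14 | (2Z,5Z)-7-[(tert-butyldimethylsilyl)oxy]-2-[(4R,5R,8Z)-10-[(tert-butyldiphenylsilyl)oxy]-4-hydroxy-4,8-dimethyl-5-[(triethylsilyl)oxy]dec-8-en-1-ylidene]-6-methylhept-5-enoic acid | OC(=O)/C(CC/C=C(/C)CO[Si](C)(C)C(C)(C)C)=C\CC[C@@](C)(O)[C@H](O[Si](CC)(CC)CC)CC/C(C)=C\CO[Si](c1ccccc1)(c1ccccc1)C(C)(C)C
F4 | step 14 | (7R)-3-{(3Z)-5-[(tert-butyldimethylsilyl)oxy]-4-methylpent-3-en-1-yl}-7-{(1R,4Z)-6-[(tert-butyldiphenylsilyl)oxy]-4-methyl-1-[(triethylsilyl)oxy]hex-4-en-1-yl}-7-methyl-6,7-dihydrooxepin-2(5H)-one | CC(C)(C)[Si](C)(C)OC/C(C)=C\CCC1=CCC[C@](C)([C@H](O[Si](CC)(CC)CC)CC/C(C)=C\CO[Si](c2ccccc2)(c2ccccc2)C(C)(C)C)OC1=O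
F5 | step 7 | (2R,3R)-3-{(3Z)-5-[(tert-butyldiphenylsilyl)oxy]-3-methylpent-3-en-1-yl}-2-methyloxirane-2-carbaldehyde | O=C[C@]1(C)O[C@@H]1CC/C(C)=C\CO[Si](c1ccccc1)(c1ccccc1)C(C)(C)C
F6 | step 7 | (2E)-3-[(2S,3R)-3-{(3Z)-5-[(tert-butyldiphenylsilyl)oxy]-3-methylpent-3-en-1-yl}-2-methyloxiran-2-yl]prop-2-enenitrile | N#C/C=C/[C@]1(C)O[C@@H]1CC/C(C)=C\CO[Si](c1ccccc1)(c1ccccc1)C(C)(C)C
F7 | step 9 | ethyl (2Z)-5-[(4-methoxybenzyl)oxy]-2-methylpent-2-enoate | CCOC(=O)/C(C)=C\CCOCc1ccc(OC)cc1
F8 | step 9 | (2Z)-5-[(4-methoxybenzyl)oxy]-2-methylpent-2-en-1-ol | OC/C(C)=C\CCOCc1ccc(OC)cc1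
F9 | step 9 | tert-butyl({(2Z)-5-[(4-methoxybenzyl)oxy]-2-methylpent-2-en-1-yl}oxy)dimethylsilane | CC(C)(C)[Si](C)(C)OC/C(C)=C\CCOCc1ccc(OC)cc1
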